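(The earlier runs and the new flask stem from a simulated flask from invented constants; scatter was added.)

The choice here is to carry one number from flask to flask, the crossover, and to reckon the alpha flask from it.

| flask | starting material | partner | catalyst | product | time |
|---|---|---|---|---|---|
| gamma | 0.0800 M | 0.240 M | 0.00240 M |  |  |
| epsilon | 0.0800 M | 0.240 M | 0.00480 M |  |  |
| eta | 0.0800 M | 0.240 M | 0.00240 M | 0.0240 M |  |
| theta | 0.0800 M | 0.720 M | 0.00240 M |  |  |
| alpha | 0.0400 M | 0.200 M | 0.00240 M |  | 170 s |

- gamma run (time / s: [product] / M): 6.8: 0.0020; 11: 0.0029; 17: 0.0031; 27: 0.0062; 43: 0.0120; 68: 0.0200; 110: 0.0361; 170: 0.0562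
- epsilon run (time / s: [product] / M): 6.8: 0.0030; 11: 0.0042; 17: 0.0083; 27: 0.0136; 43: 0.0206; 68: 0.0334; 110: 0.0538; 170: 0.0686
- eta run (time / s: [product] / M): 6.8: 0.0271; 11: 0.0310; 17: 0.0331; 27: 0.0404; 43: 0.0513; 68: 0.0669; 110: 0.0841; 170: 0.0966
- theta run (time / s: [product] / M): 6.8: 0.0022; 11: 0.0047; 17: 0.0058; 27: 0.0086; 43: 0.0161; 68: 0.0322; 110: 0.0591; 170: 0.0765

(scatter of a reading: 8 × 10⁻⁴ M)

- Overall: starting material + partner -> product, with catalyst as catalyst.
- Constant volume, constant temperature.
- A reading of a species includes what of it is bound.
- An order is taken over about fifteen percent of the charge, up and down.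

* the exponent of [catalyst] in the starting rate at the charge of the gamma run (at the point where two percent of the starting material have become product)
* the exponent of [partner] in the starting rate at the charge of the gamma run (at the point where two percent of the starting material have become product)
* product in the alpha run at 170 s, as a share of the starting material charged

Between 6.8 s and 43 s, the gamma flask turns 0.00378 s⁻¹ of its remaining starting material. Over the same times the eta flask, charged with product, turns 0.0103 s⁻¹, a faster pace than gamma's. A straight line through these two readings, against mean product, has slope 0.203 L mol⁻¹ s⁻¹. It puts the crossover at 0.0117 M, which is 14.6 % of gamma's charge. The crossover is the product at which the route through product (autocatalysis) equals the route without it.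

Joining both ends gives rate = slope × (crossover + product) × starting material left, a logistic curve.

The crossover is an amount, so in the alpha flask, with half the starting material, it stands at 29.1 % of the charge. This reckoning, which leaves out the change in partner, gives 52.7 % at 170 s. For gamma, the catalyst route's share of the rate at two percent turned gives a catalyst order of 0.879.

The forecast says “product accelerates the reaction” and gives 0.85, 0.33 and 55 %, a higher alpha figure than this reckoning's.

The simulation gives 0.88, 0.19 and 50.0 %.

    catalyst + partner ⇌ catalyst-reagent complex, settled at all times (48.90 L mol⁻¹)
    catalyst-reagent complex + starting material → product + catalyst (1.340 L mol⁻¹ s⁻¹)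
    2 partner ⇌ idle reagent dimer, settled at all times (17.50 L mol⁻¹)
    starting material + partner + product → 2 product (2.880 L² mol⁻² s⁻¹)

For the alpha flask, the joined curve, reckoned at gamma's partner level, reaches the crossover at about 99.0 s, at 29.1 % of the charge. The alpha flask stands at 50.0 % at 170 s, a share above that reckoned crossover. The epsilon flask, with twice the catalyst, takes a crossover of 29.1 % of its charge. The joined curve then reaches half of that charge at 80.8 s, and the simulated time is 81.5 s.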